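In a one-step world starting material turns into target and stays target, and your hunch is that target keeps climbing with time. The readings say otherwise: in alder the target goes from 29.9% at 8.00 min to 20.0% at 15.0 min, so target is also lost, to over-reaction product.

| flask | starting material | second substrate | protic impurity | enzyme | remark | time |
|---|---|---|---|---|---|---|
| elm | 28 mM | 14 mM | 8.4 mM | 2.2 µM | run made earlier |  |
| birch | 28 mM | 14 mM | 8.4 mM | 1.1 µM | run made earlier |  |
| alder | 28 mM | 14 mM | 8.4 mM | 4.4 µM | run made earlier |  |
| larch | 28 mM | 21 mM | 8.4 mM | 2.2 µM | run made earlier |  |
| north-west | 28 mM (fed, over 12.0 min) | 14.0 mM | 8.40 mM | 2.2 µM | all but starting material at the start; starting material goes in evenly over 12.0 min, the run ends at 15 min | 15 min |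
| south | 28 mM | 14.0 mM | 8.40 mM | 2.2 µM | a tube with plug flow, the mixed feed as stated, residence time 15 min | 15 min |
| north | 28 mM | 14.0 mM | 8.40 mM | 2.2 µM | a closed flask charged with all of it at once and left for 15 min | 15 min |
| south-west | 28 mM | 14.0 mM | 8.40 mM | 2.2 µM | a single well-mixed tank run continuously and read at steady state, 15 min in it on average |  |

- elm (time / min: target / %): 0.667: 4.0; 2.00: 9.6; 3.00: 12.9; 5.00: 17.9; 6.00: 19.6; 10.0: 21.2
- birch (time / min: target / %): 1.00: 3.0; 3.00: 6.6; 5.00: 9.8; 8.00: 12.6; 12.0: 14.2; 15.0: 14.1
- alder (time / min: target / %): 1.00: 8.8; 3.00: 21.3; 5.00: 29.0; 8.00: 29.9; 12.0: 23.9; 15.0: 20.0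
- larch (time / min: target / %): 1.33: 4.2; 2.50: 9.3; 4.00: 13.0; 8.00: 18.8; 15.0: 18.7

(standard deviation of a reading: 0.5 percentage points)

- the set-up with the highest amount of target at the outlet or at the end, in percent of the starting material put in ("none" if the first two lie within 2 percentage points) (north-west / south / north / south-west / none)
- amount of target at the outlet or at the end, in percent of the starting material put in, north-west
- amount of target at the outlet or at the end, in percent of the starting material put in, south
- amount of target at the outlet or at the end, in percent of the starting material put in, north
- amount of target at the outlet or at the end, in percent of the starting material put in, south-west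

- the stated concentrations are those of everything mixed, before any reaction; amounts are the same in each set-up
- reactions considered so far: starting material + enzyme <-> complex A; complex A -> enzyme + target; second substrate + enzyme <-> complex B; complex B -> enzyme + second product; 2 enzyme <-> resting dimer; second substrate + protic impurity -> quenched substrate; target -> over-reaction product
- the feed brings no volume worth counting
- the earlier runs were made in a closed, stirred flask

For your quick number I treat the gain of target as pseudo-first-order, with constant kf at a given enzyme charge, and its loss with constant kL. Dividing gain by loss removes time:

gain / loss = kf · c(starting material) / (kL · c(target))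

Target stands still where this equals one. I read elm, whose enzyme matches the four set-ups, taking its first reading for kf and its last as the top of the curve:

kf = 4.0% / 0.667 min = 0.0600 /min

ρ = 21.2% · exp(kf · 10.0 min) = 0.386

This ρ is the balance ratio: the value of c(target)/c(starting material) at which target stops rising, a reading with its scatter. At elm's charges, with kf and kL held, target climbs below it and falls above it. Multiplying ρ by the starting material expected at 15 min gives a balance level for each flask, and in north-west I average over ages from 3.00 min to 15 min:

north: ρ · exp(−kf · 15 min) = 15.7%

north-west: ρ · (mean of exp(−kf · age)) = 23.0%

The forecast gives 20.5% for north-west, 19.5% for south, 19.5% for north and 14.5% for south-west, and its best is none: “The top two lie within 2 points”. Here I part from it. Its north stands above my balance level, so falling, while its north-west stands below, so rising. I name north-west.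

The flask puts north-west first: north-west 21.7%, south 18.9%, north 18.9%, south-west 14.0%.

    starting material + enzyme ⇌ complex A (K = 15.0 /M, k = 23000 /M/s)
    complex A → enzyme + target (k = 5700 /min)
    second substrate + enzyme ⇌ complex B (K = 120 /M, k = 2.50 × 10⁵ /M/s)
    complex B → enzyme + second product (k = 750 /min)
    2 enzyme ⇌ resting dimer, settled at all times (K = 2.20 × 10⁵ /M)
    second substrate + protic impurity → quenched substrate (k = 26.0 /M/min)
    target → over-reaction product (k = 0.200 /min)

At 15.0 min starting material stands at 47% in north-west against 30% in north. At 12.0 min north-west has a ratio of 0.303, below ρ, and its target then goes from 18.9% to 21.7% while the ratio passes ρ and reaches 0.462 at 15.0 min. At 15.0 min north has a ratio of 0.638, also above ρ. The same north-west flask left until 60.0 min has a ratio of 1.21, far above ρ, and its target stands at 0.450%.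

The numbers in the tables come from a simulation for an exercise; the scatter is artificial.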